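**Retrosynthetic overview**
1. The strategy rests on the ester carbonyl carbon of the 15-membered lactone, which links arene carbon C4′ (para to the phenol oxygen) to the oxygen on C14. It is supplied as CO between an aryl iodide and the C14 hydroxyl by palladium-catalysed carbonylative macrolactonization.
2. The C15 bromide follows from the C15 tertiary alcohol with participation of the new ester; both silyl ethers are removed last.
3. The diol precursor gets C13–C16 by neutral Wittig olefination of a C12 aldehyde, then diimide and Corey–Bakshi–Shibata reduction (C14). C10–Br/C11–OH come from Sharpless epoxidation of the C12 allylic alcohol and bromide opening at C10.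
4. Ring A (C2–C7, Br on C6, new C2–C7 bond) comes from an asymmetric bromonium-induced cyclization of the E,E-diene of an ortho-farnesylated 4-iodophenyl acetate.
5. Ring order: the arene is bought, ring A is closed in step 5, the macrolactone in step 17.

Key step: step 17

Assumptions: chain atoms are numbered C1 (benzylic CH2), C2–C7 (ring A: C2, C3(Me)=C4, C5, C6(Br), C7(Me)), C8, C9, C10 (Br), C11 (Me, OH), C12, C13, C14 (lactone O), C15 (CBrMe2), C16 (a C15 methyl); arene C1′ (O), C2′ (CH2), C4′ (I, later C=O). (2E,6E)-Farnesyl bromide is taken as commercial. The catalyst antipode in step 5 that leads to the (2R,6S,7S) series is to be fixed in a pilot run; the (R)-form is written.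

**Step 1**
Reactants: 1 4-iodophenol; 2 (2E,6E)-farnesyl bromide
Product: 4 2-[(2E,6E)-3,7,11-trimethyldodeca-2,6,10-trien-1-yl]-4-iodophenol, via sodium 4-iodophenoxide 3 (not isolated)
Conditions: NaH, toluene, 0 °C → rt; then 2, rt
Reagents that add atoms: none
Why: Sodium phenoxides in a non-polar solvent are alkylated by allylic bromides at the ortho carbon (para position blocked by iodine), an SN2 displacement at C1 that keeps the 2E geometry (phenoxide ortho-C-allylation).

**Step 2**
Reactants: 4 2-[(2E,6E)-3,7,11-trimethyldodeca-2,6,10-trien-1-yl]-4-iodophenol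
Product: 5 2-[(2E,6E)-3,7,11-trimethyldodeca-2,6,10-trien-1-yl]-4-iodophenyl acetate
Conditions: Ac2O, pyridine, DMAP (cat.), CH2Cl2, 0 °C → rt
Reagents that add atoms: acetic anhydride, CC(=O)OC(C)=O
Why: Standard O-acetylation; the aryl ester oxygen is non-nucleophilic, so in step 5 it should not capture the C3 cation as a chromane, which an aryl silyl or alkyl ether could do.

**Step 3**
Reactants: 5 2-[(2E,6E)-3,7,11-trimethyldodeca-2,6,10-trien-1-yl]-4-iodophenyl acetate
Product: 6 2-[(2E,6E,10E)-12-hydroxy-3,7,11-trimethyldodeca-2,6,10-trien-1-yl]-4-iodophenyl acetate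
Conditions: SeO2 (cat.), t-BuOOH, salicylic acid (cat.), CH2Cl2, rt
Reagents that add atoms: tert-butyl hydroperoxide, CC(C)(C)OO
Why: Catalytic SeO2 allylic oxidation (ene reaction, then [2,3]-shift) should oxidise the E-methyl group of the least hindered terminal trisubstituted olefin to the (E)-allylic alcohol, as is usual for polyprenyl chains.

**Step 4**
Reactants: 6 2-[(2E,6E,10E)-12-hydroxy-3,7,11-trimethyldodeca-2,6,10-trien-1-yl]-4-iodophenyl acetate
Product: 7 2-[(2E,6E,10E)-12-acetoxy-3,7,11-trimethyldodeca-2,6,10-trien-1-yl]-4-iodophenyl acetate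
Conditions: Ac2O, pyridine, CH2Cl2, rt
Reagents that add atoms: acetic anhydride, CC(=O)OC(C)=O
Why: Acetylation masks the primary allylic alcohol and inductively deactivates the C10=C11 olefin toward bromonium formation in step 5.

**Step 5**
Reactants: 7 2-[(2E,6E,10E)-12-acetoxy-3,7,11-trimethyldodeca-2,6,10-trien-1-yl]-4-iodophenyl acetate
Product: 8 ring A diacetate 2-{[(1R,5S,6S)-6-[(3E)-5-acetoxy-4-methylpent-3-en-1-yl]-5-bromo-2,6-dimethylcyclohex-2-en-1-yl]methyl}-4-iodophenyl acetate (chain numbering 2R,6S,7S)
Conditions: 1,3-dibromo-5,5-dimethylhydantoin (0.55 equiv), (R)-3,3′-bis(2,4,6-triisopropylphenyl)-1,1′-binaphthalene-2,2′-diyl N-(trifluoromethylsulfonyl)thiophosphoramide (10 mol%), toluene/CH2Cl2, −78 → −40 °C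
Reagents that add atoms: 1,3-dibromo-5,5-dimethylhydantoin, CC1(C)N(Br)C(=O)N(Br)C1=O
Why: Proposed new method: the P=S Lewis base should carry Br+ from the hydantoin to one face of the C6=C7 olefin (C10=C11 is deactivated by its allylic acetate, C2=C3 by the electron-poor benzylic aryl group and it has no ring-closing path, and bromonium transfer between olefins is reversible), C2 of the C2=C3 olefin then opens the bromonium ion at C7 through a chair transition state that, from the E,E-diene, places Br, C8 and CH2Ar equatorial (Br cis to the C7 methyl and to CH2Ar, as in the target), the C3 cation loses H4 to give the endocyclic C3=C4 olefin, and the absolute sense (2R,6S,7S) comes from the catalyst; the closest known reaction types are the chiral thiophosphoramide-catalysed asymmetric bromocyclization of geranyl- and homogeranyl-arenes and the bromonium-induced 1,5-diene cyclization ended by proton loss.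

**Step 6**
Reactants: 8 ring A diacetate
Product: 9 2-{[(1R,5S,6S)-5-bromo-6-[(3E)-5-hydroxy-4-methylpent-3-en-1-yl]-2,6-dimethylcyclohex-2-en-1-yl]methyl}-4-iodophenol
Conditions: K2CO3, MeOH, 0 °C → rt
Reagents that add atoms: none
Why: Base-mediated methanolysis (transesterification) removes both acetates, and the equatorial neopentyl bromide at C6 has no anti-periplanar hydrogen and is inert to carbonate.

**Step 7**
Reactants: 9 ring A phenol with free C12 allylic alcohol
Product: 11 aryl tert-butyldimethylsilyl ether of 9 (C12 hydroxyl free), via ring A sodium phenoxide 10 (not isolated)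
Conditions: NaH (1.0 equiv), THF, 0 °C; then TBSCl, 0 °C
Reagents that add atoms: tert-butyldimethylsilyl chloride, CC(C)(C)[Si](C)(C)Cl
Why: One equivalent of NaH deprotonates only the phenol (about six pKa units more acidic than the primary alcohol), and the phenoxide is silylated chemoselectively.

**Step 8**
Reactants: 11 aryl tert-butyldimethylsilyl ether with free C12 allylic alcohol
Product: 12 (2R,6S,7S,10S,11S)-10,11-epoxy-12-ol (aryl silyl ether, ring A unchanged)
Conditions: Ti(OiPr)4 (cat.), L-(+)-diethyl tartrate, t-BuOOH, 4 Å molecular sieves, CH2Cl2, −20 °C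
Reagents that add atoms: tert-butyl hydroperoxide, CC(C)(C)OO
Why: Sharpless asymmetric epoxidation of the (E)-2-methyl allylic alcohol, in which L-(+)-tartrate delivers oxygen to the face that gives the (10S,11S)-epoxide (reagent control) and the non-allylic ring A olefin is not touched.

**Step 9**
Reactants: 12 (10S,11S)-10,11-epoxy-12-ol
Product: 13 (2R,6S,7S,10R,11S)-6,10-dibromo-11,12-diol (aryl silyl ether)
Conditions: Ti(OiPr)4, Et2NH2Br, CH2Cl2, rt
Reagents that add atoms: diethylammonium bromide, CC[NH2+]CC.[Br-]
Why: In the titanium chelate of the 2,3-epoxy alcohol, bromide should attack the carbon remote from the hydroxymethyl group (C10) with inversion, because the C12–O dipole and the chelate geometry disfavour attack at the tertiary C11 (Ti(OiPr)4-mediated C3-selective epoxy alcohol opening); this sets 10R, and C11 keeps its oxygen and configuration (11S).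

**Step 10**
Reactants: 13 (10R,11S)-6,10-dibromo-11,12-diol
Product: 14 11,12-bis(triethylsilyl) ether of 13
Conditions: Et3SiOTf, 2,6-lutidine, CH2Cl2, −78 → 0 °C
Reagents that add atoms: triethylsilyl trifluoromethanesulfonate, CC[Si](CC)(CC)OS(=O)(=O)C(F)(F)F
Why: A silyl triflate with a hindered pyridine base silylates both the primary and the hindered tertiary hydroxyl without closing the bromohydrin to an epoxide.

**Step 11**
Reactants: 14 11,12-bis(triethylsilyl) ether
Product: 16 (2R,6S,7S,10R,11S)-6,10-dibromo-11-(triethylsilyloxy)-12-aldehyde, via alkoxydimethylsulfonium chloride 15 (not isolated)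
Conditions: (COCl)2, DMSO, CH2Cl2, −78 → −30 °C; then Et3N, → 0 °C
Reagents that add atoms: none
Why: Swern conditions oxidise a primary triethylsilyl ether directly (the chlorosulfonium ion takes the unhindered ether oxygen and releases Et3SiCl) while the tertiary triethylsilyl and aryl silyl ethers stay, and the aldehyde has no α-hydrogen, so neither epimerisation nor elimination of the C10 bromide can follow.

**Step 12**
Reactants: 17 3-hydroxy-3-methylbutan-2-one
Product: 18 1-bromo-3-hydroxy-3-methylbutan-2-one
Conditions: Br2, MeOH, 0 °C → rt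
Reagents that add atoms: bromine, BrBr
Why: Acid-autocatalysed α-bromination of a methyl ketone, whose only enolisable position is the methyl group.

**Step 13**
Reactants: 18 1-bromo-3-hydroxy-3-methylbutan-2-one
Product: 20 3-hydroxy-3-methyl-1-(triphenyl-λ5-phosphanylidene)butan-2-one, via phosphonium bromide 19 (not isolated)
Conditions: PPh3, toluene, rt; then aq. NaOH, CH2Cl2
Reagents that add atoms: triphenylphosphine, c1ccc(cc1)P(c1ccccc1)c1ccccc1
Why: SN2 quaternisation of the phosphine by the α-bromo ketone and deprotonation of the acidic P–CH2–CO group give the keto-stabilised ylide.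

**Step 14**
Reactants: 16 11-(triethylsilyloxy)-12-aldehyde; 20 keto-stabilised ylide
Product: 21 (12E)-15-hydroxy-14-oxo-12-ene (enone with C13–C16 attached; ring A, both bromides and silyl ethers as in 16)
Conditions: toluene, 90 °C
Reagents that add atoms: none
Why: Wittig olefination with a stabilised ylide runs under neutral conditions (no alkoxide that could move the C11 silyl group or close an epoxide onto C10) and gives the E-enone.

**Step 15**
Reactants: 21 (12E)-enone
Product: 22 15-hydroxy-14-ketone with saturated C12–C13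
Conditions: 2-nitrobenzenesulfonyl hydrazide, Et3N, CH2Cl2, rt
Reagents that add atoms: none
Why: Diimide transfers H2 in a concerted, sterically sensitive way to the disubstituted enone C=C much faster than to the trisubstituted ring A olefin and leaves C–Br and C–I bonds alone.

**Step 16**
Reactants: 22 15-hydroxy-14-ketone
Product: 23 ring A aryl iodide with (14S)-14,15-diol, 11-O-triethylsilyl and aryl tert-butyldimethylsilyl ether (2R,6S,7S,10R,11S,14S)
Conditions: (R)-2-methyl-CBS-oxazaborolidine [(R)-1-methyl-3,3-diphenyltetrahydro-1H,3H-pyrrolo[1,2-c][1,3,2]oxazaborole], catecholborane, toluene, −78 → −40 °C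
Reagents that add atoms: none
Why: Corey–Bakshi–Shibata reduction, in which the CMe2O group acts as the large and the CH2 chain as the small substituent, so the (R)-catalyst should give the 14S carbinol (catalyst control), and catecholborane does not hydroborate the ring olefin at low temperature.

**Step 17**
Reactants: 23 ring A aryl iodide with (14S)-14,15-diol; 24 carbon monoxide
Product: 25 15-membered lactone with C15 tertiary alcohol, 11-O-triethylsilyl and aryl tert-butyldimethylsilyl ether
Conditions: Pd(OAc)2 (10 mol%), Xantphos [4,5-bis(diphenylphosphino)-9,9-dimethylxanthene] (20 mol%), CO (1 atm), iPr2NEt, 4-(dimethylamino)pyridine, toluene, 80 °C, syringe-pump addition of 23 (final 2 mM)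
Reagents that add atoms: none
Why: Pd(OAc)2 is reduced in the flask to zerovalent palladium–Xantphos, which adds oxidatively to the aryl iodide; CO inserts to give an aroylpalladium iodide (divalent palladium), 4-(dimethylamino)pyridine relays the acyl group as an N-aroylpyridinium ion, the C14 hydroxyl takes it and iPr2NEt removes HI. The closest known reaction type is the palladium-catalysed alkoxycarbonylative macrolactonization of aryl and vinyl halides that carry a remote hydroxyl. The 15-membered ring (lactone O, C=O, C4′, C3′, C2′, C1, C2, C7–C14) closes by intramolecular acyl transfer to oxygen, an exo-trig acyl substitution that forms the aryl–CO and CO–O bonds in one operation, and slow addition keeps the acyl intermediate dilute. No stereocentre is formed or touched. The step needs selectivity for the aryl iodide over the alkyl bromides (oxidative addition to Ar–I is far faster than to the hindered secondary bromides at C6 and C10) and for the secondary C14 hydroxyl over the tertiary C15 hydroxyl (steric). The C11 oxygen is silylated so that base cannot close an epoxide onto C10, the phenol is silylated so that no aryl ester oligomers form, and the equatorial C6 bromide has no anti-periplanar hydrogen for elimination.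

**Step 18**
Reactants: 25 15-membered lactone with C15 tertiary alcohol
Product: 27 bis-silylated tribromide (C15 tertiary bromide; 11-O-triethylsilyl; aryl tert-butyldimethylsilyl ether), via dioxolanylium triflate 26 (not isolated)
Conditions: Tf2O, 2,6-di-tert-butyl-4-methylpyridine, CH2Cl2, −78 °C; then Bu4NBr, −78 → 0 °C
Reagents that add atoms: tetrabutylammonium bromide, CCCC[N+](CCCC)(CCCC)CCCC.[Br-]
Why: Triflation of the only free hydroxyl (C15) ionises with participation of the C14 ester carbonyl to a 2-aryl-1,3-dioxolan-2-ylium ion, which bromide should open at the tertiary carbon C15 (the C–O bond with the most cationic character), so the C14–O bond is never broken and 14S is kept (neighbouring-group-assisted substitution, as in halide openings of acyloxonium ions), while the hindered base keeps the medium free of acid that could add to the ring olefin or strip the silyl ethers.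

**Step 19**
Reactants: 27 bis-silylated tribromide
Product: 28 CNP0215732.1 (2R,6S,7S,10R,11S,14S)
Conditions: HF·pyridine, pyridine, THF, 0 °C → rt
Reagents that add atoms: none
Why: Buffered HF·pyridine cleaves the tertiary triethylsilyl ether and the aryl tert-butyldimethylsilyl ether under non-basic conditions, so the C10/C11 bromohydrin cannot close to an epoxide and the tertiary bromide and the lactone stay intact.

**Compound list**
1 | 4-iodophenol | Oc1ccc(I)cc1 | starting material
2 | (2E,6E)-farnesyl bromide | CC(C)=CCC/C(C)=C/CC/C(C)=C/CBr | starting material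
3 | sodium 4-iodophenoxide | [Na+].[O-]c1ccc(I)cc1 | intermediate
4 | 2-[(2E,6E)-3,7,11-trimethyldodeca-2,6,10-trien-1-yl]-4-iodophenol | CC(C)=CCC/C(C)=C/CC/C(C)=C/Cc1cc(I)ccc1O | intermediate
5 | 2-[(2E,6E)-3,7,11-trimethyldodeca-2,6,10-trien-1-yl]-4-iodophenyl acetate | CC(C)=CCC/C(C)=C/CC/C(C)=C/Cc1cc(I)ccc1OC(C)=O | intermediate
6 | 2-[(2E,6E,10E)-12-hydroxy-3,7,11-trimethyldodeca-2,6,10-trien-1-yl]-4-iodophenyl acetate | OC/C(C)=C/CC/C(C)=C/CC/C(C)=C/Cc1cc(I)ccc1OC(C)=O | intermediate
7 | 2-[(2E,6E,10E)-12-acetoxy-3,7,11-trimethyldodeca-2,6,10-trien-1-yl]-4-iodophenyl acetate | CC(=O)OC/C(C)=C/CC/C(C)=C/CC/C(C)=C/Cc1cc(I)ccc1OC(C)=O | intermediate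
8 | ring A diacetate (2R,6S,7S; 10E) | CC1=CC[C@H](Br)[C@@](C)(CC/C=C(\C)COC(C)=O)[C@@H]1Cc1cc(I)ccc1OC(C)=O | intermediate
9 | ring A phenol with free C12 allylic alcohol (2R,6S,7S; 10E) | CC1=CC[C@H](Br)[C@@](C)(CC/C=C(\C)CO)[C@@H]1Cc1cc(I)ccc1O | intermediate
10 | sodium phenoxide of 9 | CC1=CC[C@H](Br)[C@@](C)(CC/C=C(\C)CO)[C@@H]1Cc1cc(I)ccc1[O-].[Na+] | intermediate
11 | aryl tert-butyldimethylsilyl ether of 9 (C12 hydroxyl free) | CC1=CC[C@H](Br)[C@@](C)(CC/C=C(\C)CO)[C@@H]1Cc1cc(I)ccc1O[Si](C)(C)C(C)(C)C | intermediate
12 | (2R,6S,7S,10S,11S)-10,11-epoxy-12-ol | CC1=CC[C@H](Br)[C@@](C)(CC[C@@H]2O[C@@]2(C)CO)[C@@H]1Cc1cc(I)ccc1O[Si](C)(C)C(C)(C)C | intermediate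
13 | (2R,6S,7S,10R,11S)-6,10-dibromo-11,12-diol | CC1=CC[C@H](Br)[C@@](C)(CC[C@@H](Br)[C@@](C)(O)CO)[C@@H]1Cc1cc(I)ccc1O[Si](C)(C)C(C)(C)C | intermediate
14 | 11,12-bis(triethylsilyl) ether of 13 | CC1=CC[C@H](Br)[C@@](C)(CC[C@@H](Br)[C@@](C)(O[Si](CC)(CC)CC)CO[Si](CC)(CC)CC)[C@@H]1Cc1cc(I)ccc1O[Si](C)(C)C(C)(C)C | intermediate
15 | C12 alkoxydimethylsulfonium chloride | CC1=CC[C@H](Br)[C@@](C)(CC[C@@H](Br)[C@@](C)(O[Si](CC)(CC)CC)CO[S+](C)C)[C@@H]1Cc1cc(I)ccc1O[Si](C)(C)C(C)(C)C.[Cl-] | intermediate
16 | (10R,11S)-11-(triethylsilyloxy)-12-aldehyde | CC1=CC[C@H](Br)[C@@](C)(CC[C@@H](Br)[C@@](C)(O[Si](CC)(CC)CC)C=O)[C@@H]1Cc1cc(I)ccc1O[Si](C)(C)C(C)(C)C | intermediate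
17 | 3-hydroxy-3-methylbutan-2-one | CC(=O)C(C)(C)O | starting material
18 | 1-bromo-3-hydroxy-3-methylbutan-2-one | BrCC(=O)C(C)(C)O | intermediate
19 | (3-hydroxy-3-methyl-2-oxobutyl)triphenylphosphonium bromide | CC(C)(O)C(=O)C[P+](c1ccccc1)(c1ccccc1)c1ccccc1.[Br-] | intermediate
20 | 3-hydroxy-3-methyl-1-(triphenyl-λ5-phosphanylidene)butan-2-one | CC(C)(O)C(=O)C=P(c1ccccc1)(c1ccccc1)c1ccccc1 | intermediate
21 | (12E)-15-hydroxy-14-oxo-12-ene (enone) | CC1=CC[C@H](Br)[C@@](C)(CC[C@@H](Br)[C@@](C)(O[Si](CC)(CC)CC)/C=C/C(=O)C(C)(C)O)[C@@H]1Cc1cc(I)ccc1O[Si](C)(C)C(C)(C)C | intermediate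
22 | 15-hydroxy-14-ketone (C12–C13 saturated) | CC1=CC[C@H](Br)[C@@](C)(CC[C@@H](Br)[C@@](C)(O[Si](CC)(CC)CC)CCC(=O)C(C)(C)O)[C@@H]1Cc1cc(I)ccc1O[Si](C)(C)C(C)(C)C | intermediate
23 | ring A aryl iodide with (14S)-14,15-diol, 11-O-triethylsilyl, aryl tert-butyldimethylsilyl ether | CC1=CC[C@H](Br)[C@@](C)(CC[C@@H](Br)[C@@](C)(O[Si](CC)(CC)CC)CC[C@H](O)C(C)(C)O)[C@@H]1Cc1cc(I)ccc1O[Si](C)(C)C(C)(C)C | intermediate
24 | carbon monoxide | [C-]#[O+] | starting material
25 | 15-membered lactone with C15 tertiary alcohol and both silyl ethers | CC1=CC[C@H](Br)[C@@]2(C)CC[C@@H](Br)[C@@](C)(O[Si](CC)(CC)CC)CC[C@@H](C(C)(C)O)OC(=O)c3ccc(O[Si](C)(C)C(C)(C)C)c(c3)C[C@H]12 | intermediate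
26 | 2-aryl-4,4-dimethyl-1,3-dioxolan-2-ylium triflate spanning C14/C15 | CC1=CC[C@H](Br)[C@@]2(C)CC[C@@H](Br)[C@@](C)(O[Si](CC)(CC)CC)CC[C@@H]4OC(=[O+]C4(C)C)c3ccc(O[Si](C)(C)C(C)(C)C)c(c3)C[C@H]12.[O-]S(=O)(=O)C(F)(F)F | intermediate
27 | bis-silylated tribromide (C15 bromide) | CC1=CC[C@H](Br)[C@@]2(C)CC[C@@H](Br)[C@@](C)(O[Si](CC)(CC)CC)CC[C@@H](C(C)(C)Br)OC(=O)c3ccc(O[Si](C)(C)C(C)(C)C)c(c3)C[C@H]12 | intermediate
28 | CNP0215732.1 (2R,6S,7S,10R,11S,14S) | CC1=CC[C@H](Br)[C@@]2(C)CC[C@@H](Br)[C@@](C)(O)CC[C@@H](C(C)(C)Br)OC(=O)c3ccc(O)c(c3)C[C@H]12 | target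

**Step count**
Total: 19 steps. Longest linear sequence: 17 steps (steps 1–11 and 14–19); steps 12–13 make the ylide.

**Steps most likely to fail**

Step 5 (Proposed new method). The bromonium ion may form on the wrong olefin, the C3 cation may lose a proton toward the exocyclic or the tetrasubstituted position, or the catalyst may discriminate poorly between the faces of an internal trisubstituted olefin. The fallback sets out from 7: the achiral bromonium salt Et2SBr·SbCl5Br in nitromethane at −25 °C (a known bromonium-induced polyene cyclization) should give racemic ring A diacetate, that is 8 together with its mirror image, the (2S,6R,7R)-ring A diacetate F1. Preparative chromatography on a chiral stationary phase removes F1, and the route is rejoined at 8.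

Step 17. Ring closure to the 15-membered lactone may be slower than intermolecular acyl transfer (oligomers) or than decay of the aroylpalladium species, because the nucleophile is a hindered secondary alcohol. The fallback sets out from 23 and separates carbonylation from ring closure: Pd(OAc)2, Xantphos, CO (1 atm), water and iPr2NEt in dioxane at 70 °C (hydroxycarbonylation of an aryl iodide) should give the seco acid F2. Shiina macrolactonization (2-methyl-6-nitrobenzoic anhydride, 4-(dimethylamino)pyridine, CH2Cl2, high dilution) at the secondary C14 hydroxyl then returns to 25.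

Step 18. Bromide may open the acyloxonium ion at C14 instead of C15 (ring-expanded lactone with inversion), the ion may lose a proton to an isopropenyl group, or the aryl silyl group may be lost through the quinoid resonance form of the cation. The fallback sets out from 25 and avoids the cation: dehydration with methyl N-(triethylammoniosulfonyl)carbamate (inner salt) in toluene at 50 °C should give the isopropenyl lactone F3. Markovnikov radical hydrobromination of its 1,1-disubstituted olefin (Co(acac)2, t-BuOOH, Et3SiH, p-toluenesulfonyl bromide, rt), which should be faster than reaction at the hindered ring A olefin, then returns to 27.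

**Further compounds**
F1 | step 5 | (2S,6R,7R)-enantiomer of ring A diacetate 8 | CC1=CC[C@@H](Br)[C@](C)(CC/C=C(\C)COC(C)=O)[C@H]1Cc1cc(I)ccc1OC(C)=O
F2 | step 17 | seco acid: 4-(tert-butyldimethylsilyloxy)-3-(ring A-methyl)benzoic acid with (10R,11S,14S)-10-bromo-11-(triethylsilyloxy)-14,15-diol chain | CC1=CC[C@H](Br)[C@@](C)(CC[C@@H](Br)[C@@](C)(O[Si](CC)(CC)CC)CC[C@H](O)C(C)(C)O)[C@@H]1Cc1cc(C(=O)O)ccc1O[Si](C)(C)C(C)(C)C
F3 | step 18 | 15-membered lactone with isopropenyl group on C14 (C15=C16) and both silyl ethers | CC1=CC[C@H](Br)[C@@]2(C)CC[C@@H](Br)[C@@](C)(O[Si](CC)(CC)CC)CC[C@@H](C(C)=C)OC(=O)c3ccc(O[Si](C)(C)C(C)(C)C)c(c3)C[C@H]12
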